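## Retrosynthetic overview

1. The side-chain oxirane is closed last, by C11–O displacement of a C10 mesylate with inversion. The C8 angelate sits on an anti-1,3-diol that comes from a C8 ketone reduced under direction of the C10 hydroxyl.
2. Key disconnection C7–C8: a light-driven (nBu4N)4[W10O32]/NiBr2 coupling of a ring alkenyl triflate with the lactol (masked aldehyde) of (3S)-3,4-dihydroxy-4-methylpentanal.
3. The lactol comes from L-malic acid (dioxolanone, MeMgBr, iBu2AlH); C10 is the malic acid stereocentre.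
4. The alkenyl triflate comes from the isopropenyl group of (S)-carvone (ozonolysis, kinetic triflation) after the ring is dressed: trans α′-hydroxylation, Mitsunobu inversion with angelic acid, Luche reduction, hydroxyl-directed epoxidation, second angelate from one batch of a mixed anhydride that also serves the third.
5. Ring order: the carbocycle is bought with carvone; the 3,4-oxirane is formed first (step 4) and the 10,11-oxirane last (step 15).

Assumption: locants follow bisabolane numbering (ring C1–C6 with esters on C1 and C2, methyl on C3, side chain on C6; side chain C7(=C14H2)–C8–C9–C10–C11), "angelate" means (2Z)-2-methylbut-2-enoate, and the oxaziridine of step 1 is used as the racemate.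

## Route

Step 1
Reactants: 1 (S)-(+)-carvone
Product: 3 (5R,6R)-6-hydroxy-2-methyl-5-(prop-1-en-2-yl)cyclohex-2-en-1-one (trans-6-hydroxycarvone), via lithium dienolate 2 (not isolated)
Conditions: LiN(iPr)2, THF, −78 °C; then (±)-trans-2-(phenylsulfonyl)-3-phenyloxaziridine, −78 °C; aq NH4Cl
Reagents that add atoms: (±)-trans-2-(phenylsulfonyl)-3-phenyloxaziridine, O=S(=O)(c1ccccc1)N1OC1c1ccccc1
Why: Kinetic α′-deprotonation gives the cross-conjugated dienolate, and the bulky oxaziridine transfers oxygen anti to the adjacent isopropenyl group (Davis enolate hydroxylation), so the carvone stereocentre sets the new carbinol trans.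

Step 2
Reactants: 3 trans-6-hydroxycarvone; 4 angelic acid
Product: 5 (1S,6R)-3-methyl-2-oxo-6-(prop-1-en-2-yl)cyclohex-3-en-1-yl (2Z)-2-methylbut-2-enoate (ester cis to isopropenyl)
Conditions: PPh3, DIAD, PhMe, 0 °C → rt
Reagents that add atoms: none
Why: Mitsunobu esterification displaces the alkoxyphosphonium by angelate in an SN2 step, inverting the carbinol to the cis (axial) ester and installing the first angelate under neutral conditions that keep the Z geometry.

Step 3
Reactants: 5 cis-angeloyloxy enone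
Product: 6 (1S,2R,6R)-2-hydroxy-3-methyl-6-(prop-1-en-2-yl)cyclohex-3-en-1-yl (2Z)-2-methylbut-2-enoate (OH, ester and isopropenyl all cis)
Conditions: NaBH4, CeCl3·7H2O, MeOH, −78 °C
Reagents that add atoms: none
Why: Luche 1,2-reduction delivers hydride axially, anti to the axial C1 ester (Felkin–Anh aligned, as in carvone to cis-carveol), giving the equatorial C2 alcohol cis to both neighbours.

Step 4
Reactants: 6 allylic alcohol
Product: 7 (1S,2S,3S,4R,6R)-3,4-epoxy-2-hydroxy-3-methyl-6-(prop-1-en-2-yl)cyclohexyl (2Z)-2-methylbut-2-enoate (oxirane O, OH, ester and isopropenyl all cis)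
Conditions: VO(acac)2 (2 mol %), tBuOOH, CH2Cl2, 0 °C → rt
Reagents that add atoms: tert-butyl hydroperoxide, CC(C)(C)OO
Why: Hydroxyl-directed VO(acac)2-catalysed epoxidation delivers oxygen to the face of the allylic C2–OH, setting C3 and C4 cis to all other ring substituents; the undirected isopropenyl and electron-poor angelate alkenes are left alone.

Step 5
Reactants: 4 angelic acid
Product: 8 (2Z)-2-methylbut-2-enoic 2,4,6-trichlorobenzoic anhydride
Conditions: 2,4,6-Cl3C6H2COCl (1.0 equiv), Et3N (1.05 equiv), PhMe, rt, 2 h; filter under argon, concentrate; kept as a PhMe stock at −20 °C (one batch for steps 6 and 14)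
Reagents that add atoms: 2,4,6-trichlorobenzoyl chloride, O=C(Cl)c1c(Cl)cc(Cl)cc1Cl
Why: The triethylammonium carboxylate attacks the acid chloride (Yamaguchi mixed-anhydride formation) with no nucleophilic catalyst present, so the Z alkene cannot isomerise by conjugate addition, and the two ortho chlorines shield the aroyl carbonyl so that alcohols later attack the angeloyl carbonyl.

Step 6
Reactants: 7 epoxy alcohol; 8 mixed anhydride
Product: 9 (1S,2S,3R,4R,6R)-3,4-epoxy-3-methyl-6-(prop-1-en-2-yl)cyclohexane-1,2-diyl bis[(2Z)-2-methylbut-2-enoate]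
Conditions: 8 (2 equiv), NaHCO3 (solid, 3 equiv), PhMe, 80 °C
Reagents that add atoms: none
Why: DMAP-free Yamaguchi-type mixed-anhydride acylation esterifies the hindered C2–OH without Z-to-E isomerisation while solid NaHCO3 takes up the liberated aroic acid and protects the oxirane; no stereocentre changes, and a prior 1,2-acyl shift would give the same diester.

Step 7
Reactants: 9 bis-angelate
Product: 11 (1S,2S,3R,4R,6S)-6-acetyl-3,4-epoxy-3-methylcyclohexane-1,2-diyl bis[(2Z)-2-methylbut-2-enoate], via ozonide 10 (not isolated)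
Conditions: O3, CH2Cl2, −78 °C (Sudan Red 7B end point); then Me2S, −78 °C → rt
Reagents that add atoms: ozone, [O-][O+]=O
Why: Ozonolysis is much faster at the electron-rich 1,1-disubstituted alkene than at the conjugated trisubstituted angelates, and the dye end point stops it there, giving the methyl ketone after reductive work-up.

Step 8
Reactants: 11 methyl ketone
Product: 13 (1S,2S,3R,4R,6S)-3,4-epoxy-3-methyl-6-[1-(trifluoromethylsulfonyloxy)ethenyl]cyclohexane-1,2-diyl bis[(2Z)-2-methylbut-2-enoate], via potassium enolate 12 (not isolated)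
Conditions: KN(SiMe3)2, THF, −78 °C; then Comins' reagent, −78 °C
Reagents that add atoms: N-(5-chloropyridin-2-yl)-1,1,1-trifluoro-N-(trifluoromethylsulfonyl)methanesulfonamide (Comins' reagent), O=S(=O)(N(c1ccc(Cl)cn1)S(=O)(=O)C(F)(F)F)C(F)(F)F
Why: The hindered amide removes a methyl proton kinetically at −78 °C and the terminal enolate is O-sulfonylated (kinetic enol triflate formation) before it can equilibrate toward C6, which would expel the β-angelate.

Step 9
Reactants: 14 L-(S)-malic acid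
Product: 15 (S)-2-(2,2-dimethyl-5-oxo-1,3-dioxolan-4-yl)acetic acid
Conditions: Me2C(OMe)2, TsOH·H2O (cat.), rt
Reagents that add atoms: 2,2-dimethoxypropane, COC(C)(C)OC
Why: Acid-catalysed transacetalisation ties the α-hydroxy acid into the five-membered dioxolanone, activating C1 and leaving the C4 acid free; the stereocentre is untouched.

Step 10
Reactants: 15 dioxolanone acid
Product: 17 (4S)-4-hydroxy-5,5-dimethyloxolan-2-one, via dihydroxy acid 16 (not isolated)
Conditions: MeMgBr (5 equiv), THF, 0 °C → rt; then 2 M HCl, rt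
Reagents that add atoms: methylmagnesium bromide, C[Mg]Br
Why: The bromomagnesium carboxylate is inert while the dioxolanone carbonyl takes up two methyl groups (Grignard double addition), and acidification closes the γ-lactone through the new tertiary alcohol without touching the carbinol stereocentre (future C10).

Step 11
Reactants: 17 hydroxy lactone
Product: 18 (4S)-5,5-dimethyloxolane-2,4-diol (lactol; both anomers)
Conditions: iBu2AlH (2.2 equiv), CH2Cl2, −78 °C; aq potassium sodium tartrate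
Reagents that add atoms: none
Why: Low-temperature iBu2AlH half-reduction of the lactone stops at the stable aluminium lactolate (lactone to lactol reduction).

Step 12
Reactants: 13 alkenyl triflate; 18 lactol
Product: 20 (1S,2S,3R,4R,6R)-6-[(5S)-5,6-dihydroxy-6-methyl-3-oxohept-1-en-2-yl]-3,4-epoxy-3-methylcyclohexane-1,2-diyl bis[(2Z)-2-methylbut-2-enoate], via hydroxy aldehyde 19 (not isolated)
Conditions: 18 (2 equiv), (nBu4N)4[W10O32] (2 mol %), NiBr2·dme (5 mol %), 4,4′-di-tert-butyl-2,2′-bipyridine (6 mol %), K2HPO4 (2 equiv), degassed MeCN, 390 nm LEDs, 25 °C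
Reagents that add atoms: none
Why: Proposed new method: formyl C–H alkenylation of an unprotected lactol with an alkenyl triflate under (nBu4N)4[W10O32]/NiBr2 dual catalysis; photoexcited [W10O32]4− abstracts the hydridic formyl hydrogen of the ring-opened tautomer 19 (abstraction at the equally hydridic anomeric C–H of 18 converges on the ring tautomer of the same product), zerovalent nickel inserts into the C–OTf bond of 13, the alkenyl nickel species captures the acyl radical, reductive elimination from trivalent nickel forms C7–C8, the reduced polyoxotungstate returns nickel to the zerovalent state and K2HPO4 takes up the triflic acid; the closest known reactions are the light-driven acylations of aryl and alkyl bromides with aldehydes under (nBu4N)4[W10O32] and a bipyridine-ligated NiBr2 catalyst, and no stereocentre is formed or touched.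

Step 13
Reactants: 20 β-hydroxy enone
Product: 21 (1S,2S,3R,4R,6R)-3,4-epoxy-3-methyl-6-[(3S,5S)-3,5,6-trihydroxy-6-methylhept-1-en-2-yl]cyclohexane-1,2-diyl bis[(2Z)-2-methylbut-2-enoate]
Conditions: Me4NBH(OAc)3, MeCN/AcOH (1:1), −30 °C
Reagents that add atoms: none
Why: In the Evans–Saksena reduction the C10 hydroxyl binds the acetoxyborohydride and delivers hydride intramolecularly through a chair transition state, so the malic acid centre sets C8 as the 1,3-anti (8S) alcohol by clean 1,2-reduction.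

Step 14
Reactants: 21 triol; 8 mixed anhydride
Product: 22 (1S,2S,3R,4R,6R)-6-[(3S,5S)-5,6-dihydroxy-6-methyl-3-{[(2Z)-2-methylbut-2-enoyl]oxy}hept-1-en-2-yl]-3,4-epoxy-3-methylcyclohexane-1,2-diyl bis[(2Z)-2-methylbut-2-enoate]
Conditions: 8 (1.3 equiv), NaHCO3 (solid, 3 equiv), PhMe, 60 °C
Reagents that add atoms: none
Why: The bulky mixed anhydride (Yamaguchi-type esterification, buffered by solid NaHCO3) acylates the allylic C8–OH in preference to the C10–OH, which is flanked by a fully substituted carbon, and the tertiary C11–OH; no stereocentre changes.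

Step 15
Reactants: 22 tris-angelate diol
Product: 24 (1S,2S,3R,4R,6R,8S,10R)-1,2,8-tris(angeloyloxy)-3,4:10,11-diepoxybisabol-7(14)-ene (target CNP0258231.4), via mesylate 23 (not isolated)
Conditions: MsCl, Et3N, CH2Cl2, −10 °C; then K2CO3, MeOH, 0 °C
Reagents that add atoms: none
Why: The secondary C10–OH is mesylated in preference to the tertiary alcohol, and the C11 alkoxide then closes the oxirane by intramolecular SN2 (Williamson-type epoxide closure), inverting the 10S sulfonate to the 10R epoxide.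

## Compound list

1 | (S)-(+)-carvone | C=C(C)[C@H]1CC=C(C)C(=O)C1 | starting material
2 | lithium (3S)-6-methyl-3-(prop-1-en-2-yl)cyclohexa-1,5-dien-1-olate (lithium dienolate of 1) | C=C(C)[C@H]1CC=C(C)C([O-])=C1.[Li+] | intermediate
3 | (5R,6R)-6-hydroxy-2-methyl-5-(prop-1-en-2-yl)cyclohex-2-en-1-one (OH trans to isopropenyl) | C=C(C)[C@H]1CC=C(C)C(=O)[C@@H]1O | intermediate
4 | angelic acid, (2Z)-2-methylbut-2-enoic acid | O=C(O)/C(C)=C\C | starting material
5 | (1S,6R)-3-methyl-2-oxo-6-(prop-1-en-2-yl)cyclohex-3-en-1-yl (2Z)-2-methylbut-2-enoate (ester cis to isopropenyl) | C=C(C)[C@H]1CC=C(C)C(=O)[C@H]1OC(=O)/C(C)=C\C | intermediate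
6 | (1S,2R,6R)-2-hydroxy-3-methyl-6-(prop-1-en-2-yl)cyclohex-3-en-1-yl (2Z)-2-methylbut-2-enoate (all cis) | C=C(C)[C@H]1CC=C(C)[C@@H](O)[C@H]1OC(=O)/C(C)=C\C | intermediate
7 | (1S,2S,3S,4R,6R)-3,4-epoxy-2-hydroxy-3-methyl-6-(prop-1-en-2-yl)cyclohexyl (2Z)-2-methylbut-2-enoate (all cis) | C=C(C)[C@H]1C[C@H]2O[C@@]2(C)[C@@H](O)[C@H]1OC(=O)/C(C)=C\C | intermediate
8 | (2Z)-2-methylbut-2-enoic 2,4,6-trichlorobenzoic anhydride | O=C(OC(=O)/C(C)=C\C)c1c(Cl)cc(Cl)cc1Cl | intermediate
9 | (1S,2S,3R,4R,6R)-3,4-epoxy-3-methyl-6-(prop-1-en-2-yl)cyclohexane-1,2-diyl bis[(2Z)-2-methylbut-2-enoate] | C=C(C)[C@H]1C[C@H]2O[C@@]2(C)[C@@H](OC(=O)/C(C)=C\C)[C@H]1OC(=O)/C(C)=C\C | intermediate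
10 | ozonide of 9: 6-(3-methyl-1,2,4-trioxolan-3-yl) analogue, both epimers at the trioxolane carbon | CC1(OCOO1)[C@H]1C[C@H]2O[C@@]2(C)[C@@H](OC(=O)/C(C)=C\C)[C@H]1OC(=O)/C(C)=C\C | intermediate
11 | (1S,2S,3R,4R,6S)-6-acetyl-3,4-epoxy-3-methylcyclohexane-1,2-diyl bis[(2Z)-2-methylbut-2-enoate] | CC(=O)[C@H]1C[C@H]2O[C@@]2(C)[C@@H](OC(=O)/C(C)=C\C)[C@H]1OC(=O)/C(C)=C\C | intermediate
12 | terminal potassium enolate of 11 | [K+].[O-]C(=C)[C@H]1C[C@H]2O[C@@]2(C)[C@@H](OC(=O)/C(C)=C\C)[C@H]1OC(=O)/C(C)=C\C | intermediate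
13 | (1S,2S,3R,4R,6S)-3,4-epoxy-3-methyl-6-[1-(trifluoromethylsulfonyloxy)ethenyl]cyclohexane-1,2-diyl bis[(2Z)-2-methylbut-2-enoate] | C=C(OS(=O)(=O)C(F)(F)F)[C@H]1C[C@H]2O[C@@]2(C)[C@@H](OC(=O)/C(C)=C\C)[C@H]1OC(=O)/C(C)=C\C | intermediate
14 | L-(S)-malic acid | OC(=O)C[C@H](O)C(=O)O | starting material
15 | (S)-2-(2,2-dimethyl-5-oxo-1,3-dioxolan-4-yl)acetic acid | OC(=O)C[C@@H]1OC(C)(C)OC1=O | intermediate
16 | (3S)-3,4-dihydroxy-4-methylpentanoic acid | OC(=O)C[C@H](O)C(C)(C)O | intermediate
17 | (4S)-4-hydroxy-5,5-dimethyloxolan-2-one | O=C1C[C@H](O)C(C)(C)O1 | intermediate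
18 | (4S)-5,5-dimethyloxolane-2,4-diol (both anomers) | OC1C[C@H](O)C(C)(C)O1 | intermediate
19 | (3S)-3,4-dihydroxy-4-methylpentanal | O=CC[C@H](O)C(C)(C)O | intermediate
20 | (1S,2S,3R,4R,6R)-6-[(5S)-5,6-dihydroxy-6-methyl-3-oxohept-1-en-2-yl]-3,4-epoxy-3-methylcyclohexane-1,2-diyl bis[(2Z)-2-methylbut-2-enoate] | C=C(C(=O)C[C@H](O)C(C)(C)O)[C@H]1C[C@H]2O[C@@]2(C)[C@@H](OC(=O)/C(C)=C\C)[C@H]1OC(=O)/C(C)=C\C | intermediate
21 | (1S,2S,3R,4R,6R)-3,4-epoxy-3-methyl-6-[(3S,5S)-3,5,6-trihydroxy-6-methylhept-1-en-2-yl]cyclohexane-1,2-diyl bis[(2Z)-2-methylbut-2-enoate] (8,10-anti) | C=C([C@H](C[C@H](O)C(C)(C)O)O)[C@H]1C[C@H]2O[C@@]2(C)[C@@H](OC(=O)/C(C)=C\C)[C@H]1OC(=O)/C(C)=C\C | intermediate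
22 | (1S,2S,3R,4R,6R)-6-[(3S,5S)-5,6-dihydroxy-6-methyl-3-{[(2Z)-2-methylbut-2-enoyl]oxy}hept-1-en-2-yl]-3,4-epoxy-3-methylcyclohexane-1,2-diyl bis[(2Z)-2-methylbut-2-enoate] | C=C([C@H](C[C@H](O)C(C)(C)O)OC(=O)/C(C)=C\C)[C@H]1C[C@H]2O[C@@]2(C)[C@@H](OC(=O)/C(C)=C\C)[C@H]1OC(=O)/C(C)=C\C | intermediate
23 | C10 methanesulfonate of 22, (3S,5S)-6-hydroxy-5-(methanesulfonyloxy) side chain | C=C([C@H](C[C@H](OS(C)(=O)=O)C(C)(C)O)OC(=O)/C(C)=C\C)[C@H]1C[C@H]2O[C@@]2(C)[C@@H](OC(=O)/C(C)=C\C)[C@H]1OC(=O)/C(C)=C\C | intermediate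
24 | (1S,2S,3R,4R,6R)-6-[(3S)-4-[(2R)-3,3-dimethyloxiran-2-yl]-3-{[(2Z)-2-methylbut-2-enoyl]oxy}but-1-en-2-yl]-3,4-epoxy-3-methylcyclohexane-1,2-diyl bis[(2Z)-2-methylbut-2-enoate] | C=C([C@H](C[C@H]1OC1(C)C)OC(=O)/C(C)=C\C)[C@H]1C[C@H]2O[C@@]2(C)[C@@H](OC(=O)/C(C)=C\C)[C@H]1OC(=O)/C(C)=C\C | target

## Step count and risks

Total step count: 15. Longest linear sequence: 11 steps (steps 1–4, 6–8 and 12–15 from carvone; step 5 makes the acylating agent and steps 9–11 are the malic acid branch).

Three steps most likely to fail: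

**Step 12 (the proposed new photochemical alkenylation).** The product enone can trap acyl radicals, the lactol can be over-oxidised back to lactone 17, hydrogen abstraction can compete at the carbinol C–H, and alkenyl triflates are untested in this manifold. The fallback uses known chemistry and sets out from lactone 17 and triflate 13. LiAlH4 reduces 17 to (3S)-4-methylpentane-1,3,4-triol F1. Et3SiOTf/2,6-lutidine gives the tris(triethylsilyl) ether F2. Swern oxidation cleaves and oxidises only the primary silyl ether to (3S)-4-methyl-3,4-bis(triethylsilyloxy)pentanal F3. A CrCl2/NiCl2 (cat.) Nozaki–Hiyama–Kishi coupling of F3 with 13 in DMF gives the allylic alcohol F4 as C8 epimers. Dess–Martin periodinane converges both epimers to the bis-silyl enone F5. HF·pyridine/pyridine in THF at 0 °C removes both silyl groups and returns to 20.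

**Step 2 (Mitsunobu inversion of an α-hydroxy enone with a hindered acid).** Elimination, aromatisation or retention could compete. The fallback sets out from 1. LiN(iPr)2/Me3SiCl gives the silyl dienol ether F6. N-Bromosuccinimide brominates it anti to the isopropenyl group to give (5R,6R)-6-bromo-2-methyl-5-(prop-1-en-2-yl)cyclohex-2-en-1-one F7. Cesium (2Z)-2-methylbut-2-enoate F8 (made from 4 and Cs2CO3) in DMF at 0 °C displaces the bromide with inversion and returns to 5.

**Step 14 (site-selective angeloylation of one of three hydroxyls).** Over-acylation or a 1,3-acyl shift to O10 could erode the selectivity. The fallback sets out from 20 and differentiates the oxygens by mechanism. A SmI2-catalysed Evans–Tishchenko reduction with acetaldehyde gives the anti-diol monoacetate F9, with the acetate on O10 and the new (8S) hydroxyl free. Mixed anhydride 8 (NaHCO3, PhMe, 60 °C) then acylates the only free secondary hydroxyl to give the angelate acetate F10. K2CO3/MeOH at 0 °C removes the acetate in preference to the hindered conjugated angelates and returns to 22.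

## Further compounds

F1 | step 12 | (3S)-4-methylpentane-1,3,4-triol | OCC[C@H](O)C(C)(C)O
F2 | step 12 | (3S)-4-methyl-1,3,4-tris(triethylsilyloxy)pentane | CC[Si](CC)(CC)OCC[C@H](O[Si](CC)(CC)CC)C(C)(C)O[Si](CC)(CC)CC
F3 | step 12 | (3S)-4-methyl-3,4-bis(triethylsilyloxy)pentanal | O=CC[C@H](O[Si](CC)(CC)CC)C(C)(C)O[Si](CC)(CC)CC
F4 | step 12 | bis-silyl allylic alcohol, C8 epimers: 6-[(5S)-3-hydroxy-6-methyl-5,6-bis(triethylsilyloxy)hept-1-en-2-yl] analogue of 20 | C=C(C(O)C[C@H](O[Si](CC)(CC)CC)C(C)(C)O[Si](CC)(CC)CC)[C@H]1C[C@H]2O[C@@]2(C)[C@@H](OC(=O)/C(C)=C\C)[C@H]1OC(=O)/C(C)=C\C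
F5 | step 12 | bis(triethylsilyl) ether of 20 | C=C(C(=O)C[C@H](O[Si](CC)(CC)CC)C(C)(C)O[Si](CC)(CC)CC)[C@H]1C[C@H]2O[C@@]2(C)[C@@H](OC(=O)/C(C)=C\C)[C@H]1OC(=O)/C(C)=C\C
F6 | step 2 | trimethylsilyl dienol ether of 1, (3S)-6-methyl-3-(prop-1-en-2-yl)-1-(trimethylsilyloxy)cyclohexa-1,5-diene | C=C(C)[C@H]1CC=C(C)C(O[Si](C)(C)C)=C1
F7 | step 2 | (5R,6R)-6-bromo-2-methyl-5-(prop-1-en-2-yl)cyclohex-2-en-1-one | C=C(C)[C@H]1CC=C(C)C(=O)[C@@H]1Br
F8 | step 2 | cesium (2Z)-2-methylbut-2-enoate | [Cs+].[O-]C(=O)/C(C)=C\C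
F9 | step 14 | O10-acetate of 21, (3S,5S)-5-acetoxy-3,6-dihydroxy side chain | C=C([C@H](C[C@H](OC(C)=O)C(C)(C)O)O)[C@H]1C[C@H]2O[C@@]2(C)[C@@H](OC(=O)/C(C)=C\C)[C@H]1OC(=O)/C(C)=C\C
F10 | step 14 | O10-acetate of 22, (3S,5S)-5-acetoxy-3-angeloyloxy-6-hydroxy side chain | C=C([C@H](C[C@H](OC(C)=O)C(C)(C)O)OC(=O)/C(C)=C\C)[C@H]1C[C@H]2O[C@@]2(C)[C@@H](OC(=O)/C(C)=C\C)[C@H]1OC(=O)/C(C)=C\C
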